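The ratio of partner to starting material charged is 70.0 %. The proposed step takes one partner per product, and partner is charged in a smaller amount than starting material. So partner is the limiting reagent and this ratio is the ceiling on product. That is the end state we expect, and the runs must tell us how fast it is approached.

| flask | starting material | partner | protic impurity | remark | time |
|---|---|---|---|---|---|
| larch | 0.10 M | 0.070 M | 2 mM | run made earlier |  |
| maple | 0.10 M | 0.070 M | 1 mM | run made earlier |  |
| alder | 0.10 M | 0.070 M | 1.5 mM | run made earlier |  |
| cedar | 0.15 M | 0.070 M | 2 mM | run made earlier |  |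
| dusk | 0.10 M (fed, over 25 h) | 0.0700 M | 2.00 mM | all else is in the flask from the start; the feed brings no volume worth counting | 30 h |
| midnight | 0.10 M | 0.0700 M (fed, over 25 h) | 2.00 mM | all else is in the flask from the start; the feed brings no volume worth counting | 30 h |
| summer | 0.10 M (in portions, 4, over 25 h) | 0.0700 M | 2.00 mM | first portion at the start, last at 25 h | 30 h |
| spring | 0.10 M (fed, over 6.0 h) | 0.0700 M | 2.00 mM | all else is in the flask from the start; the feed brings no volume worth counting | 30 h |
| winter | 0.10 M | 0.0700 M | 2.00 mM | everything together at the start | 30 h |

| run | time / h | product / % | starting material / % |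
|---|---|---|---|
| larch | 4.00 | 15.2 | 32.9 |
| larch | 8.00 | 25.2 | 30.0 |
| larch | 12.0 | 34.8 | 26.1 |
| larch | 15.0 | 39.4 | 23.3 |
| larch | 20.0 | 45.6 | 21.4 |
| larch | 25.0 | 49.0 | 21.7 |
| larch | 30.0 | 54.6 | 19.9 |
| maple | 4.00 | 15.9 | 31.2 |
| maple | 8.00 | 26.4 | 27.7 |
| maple | 12.0 | 35.8 | 28.1 |
| maple | 15.0 | 38.1 | 25.0 |
| maple | 20.0 | 44.7 | 22.9 |
| maple | 25.0 | 50.2 | 21.2 |
| maple | 30.0 | 53.6 | 20.1 |
| alder | 4.00 | 16.6 | 31.3 |
| alder | 8.00 | 27.0 | 29.4 |
| alder | 12.0 | 34.4 | 27.2 |
| alder | 15.0 | 40.1 | 25.4 |
| alder | 20.0 | 43.9 | 23.9 |
| alder | 25.0 | 49.4 | 22.5 |
| alder | 30.0 | 52.2 | 20.6 |
| cedar | 6.00 | 17.8 | 27.7 |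
| cedar | 12.0 | 28.8 | 26.7 |
| cedar | 20.0 | 36.9 | 21.5 |
| cedar | 25.0 | 37.4 | 20.6 |
| cedar | 30.0 | 40.7 | 21.3 |

(scatter of a reading: 1 percentage point)

- percentages count the starting material that a species holds: one resting dimer counts as two
- steps that have been proposed: 2 starting material <-> resting dimer; starting material + partner -> product; starting material <-> dormant form; starting material + protic impurity -> quenched substrate

* the best flask by amount of product, in percent of the starting material charged; "all alike" if 1.5 percentage points covers them all (dusk / midnight / summer / spring / winter / all alike)
* amount of product at the end, in percent of the starting material charged, dusk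
* amount of product at the end, in percent of the starting material charged, midnight
* amount of product at the end, in percent of the starting material charged, summer
* amount of product at the end, in percent of the starting material charged, spring
* amount of product at the end, in percent of the starting material charged, winter

We read the larch table column against column. At 4.00 h, 51.9 % of the charge stands in neither column, so it sits in other forms, such as the proposed resting dimer. From then to 30.0 h product gains 39 percentage points, but free starting material loses less, just 13 points. So those other forms refill it, and as a rough estimate we treat the fall of partner as a pseudo-first-order decay.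

The last larch row gives 0.0505 h⁻¹. We call this the partner clearance: the logarithm of partner charged over partner left, divided by the time. The row at 12.0 h gives a little more, 0.0573 h⁻¹, so this reading is an average over the run.

Winter is the larch recipe, so we expect about 54.6 %. In midnight, partner arrives steadily over 25 h. With the clearance acting on a steady feed, the share still present when the feed ends is one minus the exponential of minus clearance times feed time, over clearance times feed time. That is 56.8 %. The last 5.00 h shrink it to 44.1 %. So we expect 39.1 % product in midnight, less than in winter.

The forecast names winter as best: dusk 41 %, midnight 39 %, summer 41 %, spring 51 %, winter 54 %. Its ground: “Starving either reagent therefore gains nothing, and it only loses time.” We made no reckoning of our own for dusk, summer or spring.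

The flasks give dusk 44.0 %, midnight 40.4 %, summer 43.6 %, spring 52.1 % and winter 53.8 %, so winter leads, as forecast.

    2 starting material ⇌ resting dimer, settled at all times (K = 25.0 M⁻¹)
    starting material + partner → product (k = 0.0310 M⁻¹ min⁻¹)
    starting material ⇌ dormant form (K = 0.260, k = 5.90 × 10⁻⁵ min⁻¹)
    starting material + protic impurity → quenched substrate (k = 0.130 M⁻¹ min⁻¹)

Winter stands at 53.8 % against its ceiling of 70.0 %, and after 300 h it holds 70.0 %. A winter flask with 0.0625 M of partner stands 5 points from 53.8 %, so the forecast's 54 % fits the charged recipe and not that flask. Midnight keeps 42 % of its partner at 30 h, against our 44.1 %. A neighbour of midnight gets 0.018 M of partner, so its ceiling is 18.0 %. With clearance 0.0505 h⁻¹ and the same feed, 44.1 % of its partner stays, which gives 10.1 % product. The neighbour keeps 37.3 % of its partner and makes 11.3 % product.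

The runs are calculated for an exercise, noise included.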